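**Retrosynthetic overview**
1. Feature: the non-flavanone half is numbered as a chain, C1 (lactone C=O), C2, C3 (ether O–CH), C4 (lactone O–CH), C5, C6 (ether O–CH), C7 (benzylic CH). C1–C4 are oxygenated at C1 and C4, and C3 is bridged through the ring oxygen to C6. This is the pattern of an oxidised 2-alkylfuran whose side chain carries a hydroxyl β to the ring.
2. C7–OAr: a Mitsunobu coupling with inversion separates (S)-pinocembrin 15 from bicyclic alcohol 14.
3. Lactone ring (formed second): the C4–O bond leads back to tetrahydrofuran-3-one acetic acid 11 by ketone reduction and lactonisation.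
4. Tetrahydrofuran ring (formed first): the O–C3 bond leads back to 5-silyl-2-(β-hydroxyalkyl)furan 6 by singlet oxygen and 5-exo oxa-Michael closure.
5. Compound 6 comes from lithiated 2-(trimethylsilyl)furan 4 and silyloxy epoxide 3. The C6/C7 pair of 3 comes from a Sharpless kinetic resolution of allylic alcohol 1.

Key step: step 4

Assumption: 15 is bought as the natural (2S) enantiomer, and 1 and 4 are bought as such. The labels C1–C7 follow the chain numbering above.

Design remark 1: the furan carbon that becomes C1 carries SiMe3, which is lost in step 4. The endoperoxide then reaches the acid oxidation level without amine base. A carboxylate would deactivate C3 and leave the enone carbon C2 as the electrophile, which leads to a six-membered ring.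

Design remark 2: the C6/C7 pair is not taken from an α-silyloxy-phenylacetaldehyde, because such an aldehyde is configurationally fragile towards basic ylides.

**Step 1**
Reactants: 1 (±)-1-phenylprop-2-en-1-ol
Product: 2 (R)-[(2S)-oxiran-2-yl](phenyl)methanol (erythro epoxy alcohol)
Conditions: Ti(OiPr)4 (cat.), D-(−)-DIPT (cat.), t-BuOOH (0.45 equiv), 4 Å MS, CH2Cl2, −20 °C
Reagents that add atoms: tert-butyl hydroperoxide, CC(C)(C)OO
Why: Sharpless kinetic resolution, in which D-(−)-DIPT makes the (S)-alcohol the fast-reacting enantiomer and delivers oxygen to the face that gives the erythro (anti) epoxy alcohol, so C7 is selected (descriptor R in 2) and C6 is set (S) by the catalyst, while the slow (R)-alcohol stays behind and is removed by chromatography.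

**Step 2**
Reactants: 2 (R)-[(2S)-oxiran-2-yl](phenyl)methanol
Product: 3 tert-butyl(dimethyl){(R)-[(2S)-oxiran-2-yl](phenyl)methoxy}silane
Conditions: TBSCl, imidazole, DMF, 0 °C → rt
Reagents that add atoms: tert-butyl(chloro)dimethylsilane, CC(C)(C)[Si](C)(C)Cl
Why: Imidazole-promoted silylation of a secondary alcohol is mild enough that neither epoxide opening nor Payne rearrangement should intervene, and no stereocentre is touched.

**Step 3**
Reactants: 3 tert-butyl(dimethyl){(R)-[(2S)-oxiran-2-yl](phenyl)methoxy}silane; 4 2-(trimethylsilyl)furan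
Product: 6 (1R,2S)-1-[tert-butyl(dimethyl)silyl]oxy-1-phenyl-3-[5-(trimethylsilyl)furan-2-yl]propan-2-ol, via 5-lithio-2-(trimethylsilyl)furan 5 (not isolated)
Conditions: 4, n-BuLi, THF, 0 °C; then −78 °C, BF3·OEt2, 3; sat. aq. NaHCO3 quench at −78 °C
Reagents that add atoms: none
Why: α-Lithiation of the free furan position is followed by BF3-assisted SN2 opening of the terminal epoxide at its CH2 carbon (C5), which leaves C6 and C7 untouched, and at −78 °C the new C6 alkoxide stays bound to boron, which should suppress the O-to-O shift of the neighbouring silyl group.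

**Step 4**
Reactants: 6 (1R,2S)-1-[tert-butyl(dimethyl)silyl]oxy-1-phenyl-3-[5-(trimethylsilyl)furan-2-yl]propan-2-ol
Product: 11 2-[(2R,5S)-5-{(R)-[tert-butyl(dimethyl)silyl]oxy(phenyl)methyl}-3-oxooxolan-2-yl]acetic acid, via furan endoperoxide 7 (not isolated), via trimethylsilyl (Z)-4-oxoenoate 8 (not isolated), via γ-hydroxybutenolide 9 (not isolated), via bicyclic lactol 10 (not isolated)
Conditions: O2, hν (visible), TPP (cat.), CH2Cl2, −78 °C; then H2O/THF, CSA (10 mol %), −78 °C → rt
Reagents that add atoms: dioxygen, O=O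
Why: Singlet oxygen adds [4+2] across C1/C4 of the silylfuran to give 7, the silyl group shifts from C1 to the peroxide oxygen with O–O cleavage to give silyl ester 8, and water frees the (Z)-4-oxo-2-enoic acid, which rests as its ring tautomer 9. The closest known reactions are the one-pot photooxygenation/oxa-Michael conversion of 2-(β-hydroxyalkyl)furans into tetrahydrofuran-3-ones, the photooxygenation of 2-silylfurans to γ-hydroxybutenolides, and the closure of γ-(2-hydroxyalkyl)butenolides to furo[3,2-b]furanones. The C6 hydroxyl adds to C3 in a 5-exo-trig oxa-Michael closure (ring O–C3–C4–C5–C6) to give cis-fused lactol 10, which opens to keto acid 11. The new C3 centre is controlled by C6: the lactol carbon C4 of 9 epimerises freely through the open keto acid, so both faces of C3 are available (Curtin–Hammett situation), and the closure that places the large CH(OTBS)Ph group on the convex face of the forming bicyclo[3.3.0] system, that is trans to the acetic acid arm (3R), should be both faster and lead to the more stable 10. Because C3 lies α to the ketone of 11, residual cis isomer can drift the same way by enolisation without ring opening. The step needs attack at C3 rather than 6-endo attack at C2, and the base-free, mildly acidic medium secures this, because in 9 C4 is sp3 and the only acceptor is the lactone, whose β-carbon is C3.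

**Step 5**
Reactants: 11 2-[(2R,5S)-5-{(R)-[tert-butyl(dimethyl)silyl]oxy(phenyl)methyl}-3-oxooxolan-2-yl]acetic acid
Product: 13 (3aR,5S,6aR)-5-{(R)-[tert-butyl(dimethyl)silyl]oxy(phenyl)methyl}tetrahydrofuro[3,2-b]furan-2(3H)-one, via cis-hydroxy acid 12 (not isolated)
Conditions: L-Selectride (2.3 equiv), THF, −78 °C; then 1 M HCl to pH 3, 0 °C → rt
Reagents that add atoms: none
Why: In this L-Selectride reduction of a 2-substituted five-ring ketone the bulky hydride should approach anti to the adjacent lithium carboxylate arm and set C4 as R with the hydroxyl cis to the arm, after which cis γ-hydroxy acid 12 lactonises on acidification to the unstrained cis-fused bicycle.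

**Step 6**
Reactants: 13 (3aR,5S,6aR)-5-{(R)-[tert-butyl(dimethyl)silyl]oxy(phenyl)methyl}tetrahydrofuro[3,2-b]furan-2(3H)-one
Product: 14 (3aR,5S,6aR)-5-[(R)-hydroxy(phenyl)methyl]tetrahydrofuro[3,2-b]furan-2(3H)-one
Conditions: HF·pyridine, THF, 0 °C → rt
Reagents that add atoms: none
Why: Fluoride cleavage of the silyl ether is run in an acidic medium rather than with basic TBAF, so that the β-alkoxy lactone should not undergo retro-oxa-Michael opening and re-closure through the freed C7 hydroxyl.

**Step 7**
Reactants: 14 (3aR,5S,6aR)-5-[(R)-hydroxy(phenyl)methyl]tetrahydrofuro[3,2-b]furan-2(3H)-one; 15 (2S)-pinocembrin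
Product: 16 (3aR,5S,6aR)-5-[(S)-{[(2S)-5-hydroxy-4-oxo-2-phenyl-3,4-dihydro-2H-chromen-7-yl]oxy}(phenyl)methyl]tetrahydrofuro[3,2-b]furan-2(3H)-one (target)
Conditions: PPh3, DIAD, THF, 0 °C → rt
Reagents that add atoms: none
Why: In this Mitsunobu etherification the C7 alkoxyphosphonium ion is displaced in SN2 fashion with inversion (R to S), the adjacent ring oxygen disfavours ionisation, only the acidic 7-OH of 15 reacts because the 5-OH is hydrogen-bonded to the C4 carbonyl, and the near-neutral medium spares the flavanone C2 centre and the lactone.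

**Compound list**
1 | (±)-1-phenylprop-2-en-1-ol | C=CC(O)c1ccccc1 | starting material
2 | (R)-[(2S)-oxiran-2-yl](phenyl)methanol | C1O[C@@H]1[C@H](O)c1ccccc1 | intermediate
3 | tert-butyl(dimethyl){(R)-[(2S)-oxiran-2-yl](phenyl)methoxy}silane | C1O[C@@H]1[C@H](O[Si](C)(C)C(C)(C)C)c1ccccc1 | intermediate
4 | 2-(trimethylsilyl)furan | C[Si](C)(C)c1ccco1 | starting material
5 | 5-lithio-2-(trimethylsilyl)furan | [Li]c1ccc(o1)[Si](C)(C)C | intermediate
6 | (1R,2S)-1-[tert-butyl(dimethyl)silyl]oxy-1-phenyl-3-[5-(trimethylsilyl)furan-2-yl]propan-2-ol | O[C@@H](Cc1ccc(o1)[Si](C)(C)C)[C@H](O[Si](C)(C)C(C)(C)C)c1ccccc1 | intermediate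
7 | furan endoperoxide of 6 (2,3,7-trioxabicyclo[2.2.1]hept-5-ene, SiMe3 on C1 and side chain on C4, bridgeheads as a mixture) | C[Si](C)(C)C12C=CC(C[C@H](O)[C@H](O[Si](C)(C)C(C)(C)C)c3ccccc3)(OO1)O2 | intermediate
8 | trimethylsilyl (2Z,6S,7R)-7-[tert-butyl(dimethyl)silyl]oxy-6-hydroxy-4-oxo-7-phenylhept-2-enoate | C[Si](C)(C)OC(=O)/C=C\C(=O)C[C@H](O)[C@H](O[Si](C)(C)C(C)(C)C)c1ccccc1 | intermediate
9 | 5-hydroxy-5-[(2S,3R)-3-[tert-butyl(dimethyl)silyl]oxy-2-hydroxy-3-phenylpropyl]furan-2(5H)-one (lactol carbon labile) | O=C1C=CC(O)(C[C@H](O)[C@H](O[Si](C)(C)C(C)(C)C)c2ccccc2)O1 | intermediate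
10 | (3aR,5S,6aR)-5-{(R)-[tert-butyl(dimethyl)silyl]oxy(phenyl)methyl}-6a-hydroxytetrahydrofuro[3,2-b]furan-2(3H)-one | O=C1C[C@H]2O[C@H]([C@H](O[Si](C)(C)C(C)(C)C)c3ccccc3)C[C@@]2(O)O1 | intermediate
11 | 2-[(2R,5S)-5-{(R)-[tert-butyl(dimethyl)silyl]oxy(phenyl)methyl}-3-oxooxolan-2-yl]acetic acid | OC(=O)C[C@H]1O[C@H]([C@H](O[Si](C)(C)C(C)(C)C)c2ccccc2)CC1=O | intermediate
12 | 2-[(2R,3R,5S)-5-{(R)-[tert-butyl(dimethyl)silyl]oxy(phenyl)methyl}-3-hydroxyoxolan-2-yl]acetic acid | OC(=O)C[C@H]1O[C@H]([C@H](O[Si](C)(C)C(C)(C)C)c2ccccc2)C[C@H]1O | intermediate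
13 | (3aR,5S,6aR)-5-{(R)-[tert-butyl(dimethyl)silyl]oxy(phenyl)methyl}tetrahydrofuro[3,2-b]furan-2(3H)-one | O=C1C[C@H]2O[C@H]([C@H](O[Si](C)(C)C(C)(C)C)c3ccccc3)C[C@H]2O1 | intermediate
14 | (3aR,5S,6aR)-5-[(R)-hydroxy(phenyl)methyl]tetrahydrofuro[3,2-b]furan-2(3H)-one | O=C1C[C@H]2O[C@H]([C@H](O)c3ccccc3)C[C@H]2O1 | intermediate
15 | (2S)-pinocembrin, (2S)-5,7-dihydroxy-2-phenyl-2,3-dihydrochromen-4-one | Oc1cc(O)c2c(c1)O[C@H](c1ccccc1)CC2=O | starting material
16 | CNP0152032.1, (3aR,5S,6aR)-5-[(S)-{[(2S)-5-hydroxy-4-oxo-2-phenyl-3,4-dihydro-2H-chromen-7-yl]oxy}(phenyl)methyl]tetrahydrofuro[3,2-b]furan-2(3H)-one | O=C1C[C@H]2O[C@H]([C@@H](Oc3cc(O)c4c(c3)O[C@H](c3ccccc3)CC4=O)c3ccccc3)C[C@H]2O1 | target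

Total step count: 7. Longest linear sequence: 7 steps (1 → 16).

**Steps most likely to fail**

*Step 4.*
- Risk: the hydroxyl may close on C2 through the small share of open keto acid and give a six-membered ring. The lactol may lose water towards C5. Face selection at C3 may be weak.
- Fallback: C4 is fixed before the ether bond is made. The fallback sets out from 6.
- The photooxygenation is run as in step 4 as far as 9 at −78 °C, without the acid catalyst. Et2BOMe and NaBH4 in THF/MeOH at −78 °C (Narasaka–Prasad 1,3-syn reduction of the open β-hydroxy ketone tautomer) should then give (2Z,4R,6S,7R)-7-[tert-butyl(dimethyl)silyl]oxy-4,6-dihydroxy-7-phenylhept-2-enoic acid F1.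
- On acidification F1 closes to (5R)-5-[(2S,3R)-3-[tert-butyl(dimethyl)silyl]oxy-2-hydroxy-3-phenylpropyl]furan-2(5H)-one F2.
- Catalytic DBU in CH2Cl2 then effects the oxa-Michael closure. Only C3 is electrophilic in F2, and the cis ring fusion forces C3 to follow C4.
- The fallback comes back to the route at 13 and also replaces step 5.

*Step 5.*
- Risk: facial selectivity may be poor, because the face anti to the acetic acid arm is the one that carries the large C6 substituent.
- Fallback: both alcohol epimers are made to converge. The fallback sets out from 11.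
- Reduction with NaBH4 in MeOH and acidification lets the cis-hydroxy acid close to 13 by itself.
- 2-[(2R,3S,5S)-5-{(R)-[tert-butyl(dimethyl)silyl]oxy(phenyl)methyl}-3-hydroxyoxolan-2-yl]acetic acid F3 cannot form a trans-fused lactone and is taken out by bicarbonate extraction.
- Mitsunobu lactonisation of F3 (PPh3, DIAD, THF) activates the C4 hydroxyl, and the carboxylate displaces it intramolecularly with inversion.
- The fallback comes back to the route at 13.

*Step 7.*
- Risk: activation and displacement at the hindered benzylic carbinol may be slow. Elimination towards C6 or partial ionisation could erode the inversion.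
- Fallback: activation and displacement are separated. The fallback sets out from 14.
- MsCl and Et3N in CH2Cl2 at −20 °C should give (R)-[(3aR,5S,6aR)-2-oxohexahydrofuro[3,2-b]furan-5-yl](phenyl)methyl methanesulfonate F4.
- F4 is displaced in SN2 fashion by the 7-phenoxide of 15, made with one equivalent of Cs2CO3 in DMF at 0 °C → rt. Only the most acidic hydroxyl is ionised, and the flavanone ring should stay closed.
- The fallback comes back to the route at 16.

**Further compounds**
F1 | step 4 | (2Z,4R,6S,7R)-7-[tert-butyl(dimethyl)silyl]oxy-4,6-dihydroxy-7-phenylhept-2-enoic acid | OC(=O)/C=C\[C@H](O)C[C@H](O)[C@H](O[Si](C)(C)C(C)(C)C)c1ccccc1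
F2 | step 4 | (5R)-5-[(2S,3R)-3-[tert-butyl(dimethyl)silyl]oxy-2-hydroxy-3-phenylpropyl]furan-2(5H)-one | O=C1C=C[C@@H](C[C@H](O)[C@H](O[Si](C)(C)C(C)(C)C)c2ccccc2)O1
F3 | step 5 | 2-[(2R,3S,5S)-5-{(R)-[tert-butyl(dimethyl)silyl]oxy(phenyl)methyl}-3-hydroxyoxolan-2-yl]acetic acid | OC(=O)C[C@H]1O[C@H]([C@H](O[Si](C)(C)C(C)(C)C)c2ccccc2)C[C@@H]1O
F4 | step 7 | (R)-[(3aR,5S,6aR)-2-oxohexahydrofuro[3,2-b]furan-5-yl](phenyl)methyl methanesulfonate | O=C1C[C@H]2O[C@H]([C@H](OS(C)(=O)=O)c3ccccc3)C[C@H]2O1
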